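All runs stem from a simulated flask from invented constants; noise was put on by code.

The easy step is a subtraction on the north-east run: D stops at 78.8%, so it has lost 21.2% of its charge. If D and E pair one to one and X took the rest of E, then X took 0.888 equiv.

| flask | D | X | E | remark | time |
|---|---|---|---|---|---|
| north | 0.18 M | 0.20 equiv | 1.1 equiv | run made earlier |  |
| north-east | 0.18 M | 7 equiv | 1.1 equiv | run made earlier |  |
| green | 0.18 M | 0.150 equiv | 1.10 equiv |  | 15 min |
| ochre | 0.18 M | 0.500 equiv | 1.10 equiv |  | 15 min |
| grey | 0.18 M | 1.50 equiv | 1.10 equiv |  | 15 min |
| teal | 0.18 M | 5.00 equiv | 1.10 equiv |  | 15 min |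

| run | time / min | L / % | D / % |
|---|---|---|---|
| north | 1.00 | 1.2 | 89.5 |
| north | 2.50 | 2.3 | 73.7 |
| north | 5.00 | 2.9 | 59.8 |
| north | 8.00 | 5.7 | 46.2 |
| north-east | 0.667 | 1.7 | 93.3 |
| north-east | 1.33 | 3.6 | 88.4 |
| north-east | 3.00 | 14.7 | 81.3 |
| north-east | 8.00 | 19.1 | 78.8 |

(standard deviation of a reading: 1 percentage point)

- "hardly changes" means that all values lie within two and a half points (for a concentration: within two and a half percent of the largest)

* [L] at the end for green, ochre, grey, teal, in this order
* the shape of the row from first to last (rises, then falls / hardly changes / falls, then rises / rises all the way / falls all the way)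

I divide each take by the mean amount of the taker, replacing each curve by its mean: 0.894 equiv of D and 6.56 equiv of X. That gives a reading of 1.75. This is the split, how many times more readily one equiv of D takes E than one equiv of X does, a selectivity factor for E.

On teal, my own reckoning starts from the rates: D takes 25.9% of the E used at the start, which would cost D 28.5% of its charge. Over the run, the take by D slows by a mean factor of 0.857 and the take by X by 0.919. The factor for X is larger, so in my estimate the share of D drops to 24.6% and D loses 27.1%. That correction is 1.40% of the D charged, beside a scatter of 1 percentage point. Stretching the time of the last north-east reading by the ratio of X puts my estimate of the teal stop at 11.2 min, before 15 min. By its last reading, north-east had turned 90.1% of its lost D into L, so I expect c_L of 0.0439 M on teal.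

The forecast gives 0.01 M, 0.028 M, 0.06 M and 0.044 M, a row that rises, then falls, on the grounds that “Low X is limited by the X available, high X by the loss of E”.

The flask gives 0.00892 M, 0.0259 M, 0.0513 M and 0.0470 M, a row that rises, then falls.

    Z → J (k = 0.00469 s⁻¹)
    E + X → Z (k = 0.00643 M⁻¹ s⁻¹)
    D + E → G (k = 0.0121 M⁻¹ s⁻¹)
    G + Z → L (k = 0.205 M⁻¹ s⁻¹)

The loss of E weighs on teal: with E held at its charge the same flask gives 0.156 M, against 0.0470 M as it runs, and E stands at 0.25% of its charge at 15.0 min. Read again from the end of teal, with D at 71.6% and X at 84%, the split is 1.87, against 1.75. On grey, with D at 48.1% and X at 68% at 15.0 min, the split is 1.82.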